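**Plan**

- Retrosynthesis (labdane numbering: ring A = C1–C5, C10; ring B = C5–C10; C17 on C8; C20 = methyl on C10): the acetate and both acids are unmasked last; the C6=C7 alkene with its allylic C5–H is traced to a 5-en-7-ol (reductive 1,3-transposition) and so to a 5-en-7-one; ring B is then cut at C5–C6 and C9–C10 (formal [4+2], Robinson type); the acyclic partner is cut at C8=C9 (Knoevenagel) and C12–C13 (Negishi).
- Forward: ring A is bought as 2,2,6-trimethylcyclohexanone; the side-chain aldehyde is made in four steps and condensed with a γ-phosphono acetoacetate; the alkylidene is joined to the enol silane of ring A in one flask (C9–C10 by Michael addition, then C5=C6 by intramolecular olefination), which closes ring B; reduction, transposition and protecting-group exchange finish the route.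
- Enabling feature: in ring B, C10 is the α-carbon and C5 the carbonyl carbon of a ketone with a single enolisable position; C9 is β to the C17 carboxyl on C8; the C6=C7 alkene is a masked C7 ketone, so C8 sits in a β-keto ester and C6 can be a phosphonate carbanion.
- Stereochemistry: C10 and C9 from the copper–bis(oxazoline)-controlled Michael step; C8 by equilibration of the β-keto ester; C7 by axial hydride delivery; C5 by suprafacial hydrogen transfer from a C7 diazene; the 13E alkene from anti hydroiodination and a stereoretentive coupling.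

Key step: step 8

Which enantiomer of the ligand gives the 9R,10S adduct is to be established by a test run.

**Route**

Step 1
Reactants: 1 2,2,6-trimethylcyclohexan-1-one
Product: 2 trimethyl[(2,6,6-trimethylcyclohex-1-en-1-yl)oxy]silane
Conditions: LiN(i-Pr)2, THF, −78 to 0 °C; then Me3SiCl, −78 °C to rt
Reagents that add atoms: chlorotrimethylsilane, C[Si](C)(C)Cl
Why: Lithium enolate formation and O-silylation (silyl enol ether synthesis) can give only one regioisomer because C6–H is the sole enolisable hydrogen of 1, C2 being quaternary.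

Step 2
Reactants: 3 (diethoxyphosphoryl)acetic acid; 4 2,2-dimethyl-1,3-dioxane-4,6-dione (Meldrum's acid)
Product: 6 tert-butyl 4-(diethoxyphosphoryl)-3-oxobutanoate, via acyl Meldrum's acid 5 (not isolated)
Conditions: DCC, DMAP, CH2Cl2, 0 °C to rt; filter; then t-BuOH, toluene, 90 °C
Reagents that add atoms: tert-butanol, CC(C)(C)O
Why: C-Acylation of Meldrum's acid by the carbodiimide-activated acid and thermal alcoholysis of the acyl Meldrum's acid through its acylketene is the standard β-keto ester synthesis and leaves the phosphonate untouched.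

Step 3
Reactants: 7 tert-butyl(diphenyl)(prop-2-yn-1-yloxy)silane
Product: 8 tert-butyl 4-{[tert-butyl(diphenyl)silyl]oxy}but-2-ynoate
Conditions: n-BuLi, THF, −78 °C; then Boc2O, −78 °C to rt
Reagents that add atoms: di-tert-butyl dicarbonate, CC(C)(C)OC(=O)OC(=O)OC(C)(C)C
Why: Alkoxycarbonylation of the lithium acetylide with Boc2O gives the tert-butyl ynoate directly, the silyl ether being inert to n-BuLi at −78 °C.

Step 4
Reactants: 8 tert-butyl 4-{[tert-butyl(diphenyl)silyl]oxy}but-2-ynoate
Product: 9 tert-butyl (2Z)-4-{[tert-butyl(diphenyl)silyl]oxy}-3-iodobut-2-enoate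
Conditions: NaI, AcOH, 70 °C
Reagents that add atoms: sodium iodide, [Na+].[I-]
Why: Conjugate hydroiodination of the ynoate is an anti addition (iodide at C3, proton at C2), so iodine ends cis to the ester, which fixes the later 13E geometry.

Step 5
Reactants: 9 tert-butyl (2Z)-4-{[tert-butyl(diphenyl)silyl]oxy}-3-iodobut-2-enoate; 10 bromo[2-(1,3-dioxolan-2-yl)ethyl]zinc (commercial THF solution)
Product: 11 tert-butyl (2E)-3-({[tert-butyl(diphenyl)silyl]oxy}methyl)-5-(1,3-dioxolan-2-yl)pent-2-enoate
Conditions: Pd(PPh3)4 (5 mol%), THF, 25 to 45 °C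
Reagents that add atoms: none
Why: Negishi sp3–sp2 coupling at the electron-poor alkenyl iodide proceeds with retention of alkene geometry and tolerates ester, silyl ether and acetal, so the chain carbon ends cis to the ester.

Step 6
Reactants: 11 tert-butyl (2E)-3-({[tert-butyl(diphenyl)silyl]oxy}methyl)-5-(1,3-dioxolan-2-yl)pent-2-enoate
Product: 12 tert-butyl (2E)-3-({[tert-butyl(diphenyl)silyl]oxy}methyl)-6-oxohex-2-enoate
Conditions: TsOH·H2O (cat.), acetone/H2O 10:1, 50 °C
Reagents that add atoms: water, O
Why: Acid-catalysed acetal hydrolysis frees the aldehyde under conditions too mild to cleave the tert-butyl ester or the tert-butyldiphenylsilyl ether.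

Step 7
Reactants: 12 tert-butyl (2E)-3-({[tert-butyl(diphenyl)silyl]oxy}methyl)-6-oxohex-2-enoate; 6 tert-butyl 4-(diethoxyphosphoryl)-3-oxobutanoate
Product: 13 di-tert-butyl (6E)-6-({[tert-butyl(diphenyl)silyl]oxy}methyl)-2-[(diethoxyphosphoryl)acetyl]octa-2,6-dienedioate (2E/2Z mixture)
Conditions: piperidine (10 mol%), AcOH (10 mol%), CH2Cl2, 4 Å molecular sieves, 0 °C to rt
Reagents that add atoms: none
Why: Knoevenagel condensation occurs at the methylene flanked by ketone and ester, which is far more acidic than the phosphonate methylene, and either alkylidene isomer can enter the next step.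

Step 8
Reactants: 2 trimethyl[(2,6,6-trimethylcyclohex-1-en-1-yl)oxy]silane; 13 di-tert-butyl (6E)-6-({[tert-butyl(diphenyl)silyl]oxy}methyl)-2-[(diethoxyphosphoryl)acetyl]octa-2,6-dienedioate
Product: 15 di-tert-butyl (9R,10S,13E)-16-{[tert-butyl(diphenyl)silyl]oxy}-7-oxolabda-5,13-diene-15,17-dioate (C8 ester trans to the C9 chain; C9 chain cis to the C10 methyl), via Michael adduct 14 (not isolated)
Conditions: Cu(OTf)2 (10 mol%), t-Bu-box [2,2'-(propane-2,2-diyl)bis(4-tert-butyl-4,5-dihydrooxazole)] (11 mol%, whichever enantiomer leads to the 9R,10S series), (CF3)2CHOH (1.2 equiv), CH2Cl2, −78 to −20 °C; evaporate; then LiN(i-Pr)2 (2.3 equiv), THF, −78 to 50 °C; aq. NH4Cl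
Reagents that add atoms: none
Why: Proposed new method: the alkylidene, chelated through both carbonyls to divalent copper, is attacked at C9 by the tetrasubstituted enol silane in a Mukaiyama–Michael addition that forms the C9–C10 bond, the alcohol additive releasing the β-keto ester and turning the catalyst over; deprotonation of adduct 14 to its phosphonate dianion then brings about a 6-exo-trig addition of C6 to the non-enolisable ring A carbonyl and loss of diethyl phosphate, which forms the C5=C6 bond and closes ring B. The closest known reactions are the copper–bis(oxazoline)-catalysed Mukaiyama–Michael addition to alkylidene malonates and the Robinson-type Michael/intramolecular Horner–Wadsworth–Emmons annulation with γ-phosphono acetoacetate dianions; new here are the very hindered enol silane and the joining of both events in one flask. C10 (quaternary) and C9 are set in the first event: the tert-butyl groups of the ligand shield one face of the planar chelate, and a compact endo-type approach that turns the gem-dimethyl carbon of 2 away from the chelate should put the C10 methyl and the C9 chain cis; C8 then settles as the equatorial ester trans to that chain by enolisation of the β-keto ester. Regiochemistry needs no control: 1 has one enolisable position, C9 is the only doubly activated acceptor carbon, and the C5 carbonyl is the only one the dianion carbon can reach through a six-membered transition state.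

Step 9
Reactants: 15 di-tert-butyl (9R,10S,13E)-16-{[tert-butyl(diphenyl)silyl]oxy}-7-oxolabda-5,13-diene-15,17-dioate
Product: 16 di-tert-butyl (9R,10S,13E)-16-{[tert-butyl(diphenyl)silyl]oxy}-7-hydroxylabda-5,13-diene-15,17-dioate (7-OH cis to the C10 methyl and trans to the C8 ester)
Conditions: NaBH4, CeCl3·7H2O, MeOH/THF, −78 to −40 °C
Reagents that add atoms: none
Why: Luche 1,2-reduction of the enone carbonyl should deliver hydride axially to C7 from the face opposite the C10 methyl, as with steroidal 4-en-3-ones, giving the pseudo-equatorial 7-alcohol cis to that methyl and trans to the equatorial C8 ester.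

Step 10
Reactants: 16 di-tert-butyl (9R,10S,13E)-16-{[tert-butyl(diphenyl)silyl]oxy}-7-hydroxylabda-5,13-diene-15,17-dioate
Product: 19 di-tert-butyl (5R,8S,9R,10S,13E)-16-{[tert-butyl(diphenyl)silyl]oxy}labda-6,13-diene-15,17-dioate, via sulfonylhydrazide 17 (not isolated), via allylic diazene 18 (not isolated)
Conditions: 2-O2NC6H4SO2NHNH2, PPh3, DEAD, THF, −30 °C; then rt
Reagents that add atoms: none
Why: Reductive 1,3-transposition of the allylic alcohol: Mitsunobu displacement by the sulfonylhydrazide inverts C7, loss of 2-nitrobenzenesulfinic acid gives the monoalkyl diazene, and its retro-ene loss of N2 transfers hydrogen suprafacially to C5 on the face trans to the C10 methyl while the alkene moves to C6=C7, which sets the trans ring fusion.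

Step 11
Reactants: 19 di-tert-butyl (5R,8S,9R,10S,13E)-16-{[tert-butyl(diphenyl)silyl]oxy}labda-6,13-diene-15,17-dioate
Product: 20 di-tert-butyl (5R,8S,9R,10S,13E)-16-hydroxylabda-6,13-diene-15,17-dioate
Conditions: HF·pyridine, pyridine, THF, 0 °C to rt
Reagents that add atoms: none
Why: Buffered fluoride cleavage of the primary silyl ether (desilylation) is non-basic and so leaves the tert-butyl esters and the allylic, ester-bearing C8 centre unchanged.

Step 12
Reactants: 20 di-tert-butyl (5R,8S,9R,10S,13E)-16-hydroxylabda-6,13-diene-15,17-dioate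
Product: 21 di-tert-butyl (5R,8S,9R,10S,13E)-16-acetoxylabda-6,13-diene-15,17-dioate
Conditions: Ac2O, pyridine, DMAP (cat.), CH2Cl2, 0 °C to rt
Reagents that add atoms: acetic anhydride, CC(=O)OC(C)=O
Why: Acylation of the primary allylic alcohol with Ac2O under nucleophilic catalysis is carried out while both acids are still tert-butyl esters, so no mixed anhydride can form.

Step 13
Reactants: 21 di-tert-butyl (5R,8S,9R,10S,13E)-16-acetoxylabda-6,13-diene-15,17-dioate
Product: 22 (5R,8S,9R,10S,13E)-16-acetoxylabda-6,13-diene-15,17-dioic acid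
Conditions: CF3CO2H/CH2Cl2 1:3, 0 °C to rt
Reagents that add atoms: none
Why: Acidolysis of the two tert-butyl esters (loss of isobutene) needs no base or nucleophile and so should spare the acetate, the configuration at C8 and the positions of both alkenes.

**Compound list**

1 | 2,2,6-trimethylcyclohexan-1-one | CC1CCCC(C)(C)C1=O | starting material
2 | trimethyl[(2,6,6-trimethylcyclohex-1-en-1-yl)oxy]silane | CC1=C(O[Si](C)(C)C)C(C)(C)CCC1 | intermediate
3 | (diethoxyphosphoryl)acetic acid | CCOP(=O)(CC(=O)O)OCC | starting material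
4 | 2,2-dimethyl-1,3-dioxane-4,6-dione (Meldrum's acid) | CC1(C)OC(=O)CC(=O)O1 | starting material
5 | 5-[2-(diethoxyphosphoryl)-1-hydroxyethylidene]-2,2-dimethyl-1,3-dioxane-4,6-dione (acyl Meldrum's acid) | CCOP(=O)(CC(O)=C1C(=O)OC(C)(C)OC1=O)OCC | intermediate
6 | tert-butyl 4-(diethoxyphosphoryl)-3-oxobutanoate | CCOP(=O)(CC(=O)CC(=O)OC(C)(C)C)OCC | intermediate
7 | tert-butyl(diphenyl)(prop-2-yn-1-yloxy)silane | C#CCO[Si](c1ccccc1)(c1ccccc1)C(C)(C)C | starting material
8 | tert-butyl 4-{[tert-butyl(diphenyl)silyl]oxy}but-2-ynoate | CC(C)(C)OC(=O)C#CCO[Si](c1ccccc1)(c1ccccc1)C(C)(C)C | intermediate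
9 | tert-butyl (2Z)-4-{[tert-butyl(diphenyl)silyl]oxy}-3-iodobut-2-enoate | CC(C)(C)[Si](c1ccccc1)(c1ccccc1)OC/C(I)=C/C(=O)OC(C)(C)C | intermediate
10 | bromo[2-(1,3-dioxolan-2-yl)ethyl]zinc | Br[Zn]CCC1OCCO1 | starting material
11 | tert-butyl (2E)-3-({[tert-butyl(diphenyl)silyl]oxy}methyl)-5-(1,3-dioxolan-2-yl)pent-2-enoate | CC(C)(C)[Si](c1ccccc1)(c1ccccc1)OC/C(=C/C(=O)OC(C)(C)C)CCC1OCCO1 | intermediate
12 | tert-butyl (2E)-3-({[tert-butyl(diphenyl)silyl]oxy}methyl)-6-oxohex-2-enoate | CC(C)(C)[Si](c1ccccc1)(c1ccccc1)OC/C(=C/C(=O)OC(C)(C)C)CCC=O | intermediate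
13 | di-tert-butyl (6E)-6-({[tert-butyl(diphenyl)silyl]oxy}methyl)-2-[(diethoxyphosphoryl)acetyl]octa-2,6-dienedioate (2E/2Z mixture) | CC(C)(C)[Si](c1ccccc1)(c1ccccc1)OC/C(=C/C(=O)OC(C)(C)C)CCC=C(C(=O)OC(C)(C)C)C(=O)CP(=O)(OCC)OCC | intermediate
14 | di-tert-butyl (3R,6E)-6-({[tert-butyl(diphenyl)silyl]oxy}methyl)-2-[(diethoxyphosphoryl)acetyl]-3-[(1S)-1,3,3-trimethyl-2-oxocyclohexyl]oct-6-enedioate (C2 epimers; Michael adduct) | CC(C)(C)[Si](c1ccccc1)(c1ccccc1)OC/C(=C/C(=O)OC(C)(C)C)CC[C@@H]([C@]1(C)CCCC(C)(C)C1=O)C(C(=O)OC(C)(C)C)C(=O)CP(=O)(OCC)OCC | intermediate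
15 | di-tert-butyl (9R,10S,13E)-16-{[tert-butyl(diphenyl)silyl]oxy}-7-oxolabda-5,13-diene-15,17-dioate (C8 ester trans to the C9 chain) | CC(C)(C)[Si](c1ccccc1)(c1ccccc1)OC/C(=C/C(=O)OC(C)(C)C)CC[C@@H]1[C@@H](C(=O)OC(C)(C)C)C(=O)C=C2C(C)(C)CCC[C@@]12C | intermediate
16 | di-tert-butyl (9R,10S,13E)-16-{[tert-butyl(diphenyl)silyl]oxy}-7-hydroxylabda-5,13-diene-15,17-dioate (7-OH cis to the C10 methyl, trans to the C8 ester) | CC(C)(C)[Si](c1ccccc1)(c1ccccc1)OC/C(=C/C(=O)OC(C)(C)C)CC[C@@H]1[C@@H](C(=O)OC(C)(C)C)[C@H](O)C=C2C(C)(C)CCC[C@@]12C | intermediate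
17 | di-tert-butyl (9R,10S,13E)-16-{[tert-butyl(diphenyl)silyl]oxy}-7-[1-(2-nitrobenzenesulfonyl)hydrazinyl]labda-5,13-diene-15,17-dioate (nitrogen on C7 trans to the C10 methyl) | CC(C)(C)[Si](c1ccccc1)(c1ccccc1)OC/C(=C/C(=O)OC(C)(C)C)CC[C@@H]1[C@@H](C(=O)OC(C)(C)C)[C@@H](N(N)S(=O)(=O)c3ccccc3[N+](=O)[O-])C=C2C(C)(C)CCC[C@@]12C | intermediate
18 | di-tert-butyl (9R,10S,13E)-16-{[tert-butyl(diphenyl)silyl]oxy}-7-diazenyllabda-5,13-diene-15,17-dioate (diazene on C7 trans to the C10 methyl) | CC(C)(C)[Si](c1ccccc1)(c1ccccc1)OC/C(=C/C(=O)OC(C)(C)C)CC[C@@H]1[C@@H](C(=O)OC(C)(C)C)[C@@H](N=N)C=C2C(C)(C)CCC[C@@]12C | intermediate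
19 | di-tert-butyl (5R,8S,9R,10S,13E)-16-{[tert-butyl(diphenyl)silyl]oxy}labda-6,13-diene-15,17-dioate | CC(C)(C)[Si](c1ccccc1)(c1ccccc1)OC/C(=C/C(=O)OC(C)(C)C)CC[C@@H]1[C@@H](C(=O)OC(C)(C)C)C=C[C@@H]2C(C)(C)CCC[C@@]12C | intermediate
20 | di-tert-butyl (5R,8S,9R,10S,13E)-16-hydroxylabda-6,13-diene-15,17-dioate | OC/C(=C/C(=O)OC(C)(C)C)CC[C@@H]1[C@@H](C(=O)OC(C)(C)C)C=C[C@@H]2C(C)(C)CCC[C@@]12C | intermediate
21 | di-tert-butyl (5R,8S,9R,10S,13E)-16-acetoxylabda-6,13-diene-15,17-dioate | CC(=O)OC/C(=C/C(=O)OC(C)(C)C)CC[C@@H]1[C@@H](C(=O)OC(C)(C)C)C=C[C@@H]2C(C)(C)CCC[C@@]12C | intermediate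
22 | (5R,8S,9R,10S,13E)-16-acetoxylabda-6,13-diene-15,17-dioic acid | CC(=O)OC/C(=C/C(=O)O)CC[C@@H]1[C@@H](C(=O)O)C=C[C@@H]2C(C)(C)CCC[C@@]12C | target

**Step count and risks**

Total step count: 13. Longest linear sequence: 11 steps (7 to 22, steps 3 to 13).

Steps most likely to fail:

1. Step 8 (Proposed new method). The catalyst-bound alkylidene may be attacked from both faces because the enol silane is fully substituted and very hindered, so that enantioface control and the C9/C10 relationship are lost; the phosphoryl oxygen may also compete for the copper centre. The fallback uses known chemistry in the racemic series followed by resolution. It sets out from 2 and 13. Yb(OTf)3-catalysed Mukaiyama–Michael addition in CH2Cl2 should give 14 as the racemate, that is, together with ent-14 F1, and the adduct is isolated. LiN(i-Pr)2 (2.3 equiv) in THF then effects the Horner–Wadsworth–Emmons closure to 15 together with ent-15 F2. Luche reduction as in step 9 gives 16 together with ent-16 F3. Esterification with (S)-methoxy(phenyl)acetic acid (DCC, DMAP) gives the O-methylmandelate ester F4 (from 16) and the O-methylmandelate ester F5 (from ent-16), which are diastereomers and are separated by chromatography. Methanolysis of F4 (K2CO3, MeOH) returns 16, and the route goes on with step 10.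

2. Step 10. Displacement at C7 may be slow because the carbinol is flanked by the C8 tert-butyl ester, so that elimination to the 5,7-dienoate competes with substitution. The fallback sets out from 16. Formylation (HCO2H, DCC, DMAP) gives the allylic formate F6. Pd(OAc)2 with n-Bu3P in THF at reflux should ionise it with inversion to the allylpalladium complex; loss of CO2 and hydride transfer from palladium to the more substituted terminus C5, on the face opposite to the former C7–O bond, then give 19 directly.

3. Step 9. Hydride may be delivered to the other face of C7, since the C8 ester and cerium binding to the β-keto ester may override the usual axial preference; the C7 epimer would lead to the cis ring fusion. The fallback sets out from 15 and uses a reagent-controlled Corey–Bakshi–Shibata reduction (oxazaborolidine enantiomer matched to the required face, catecholborane, toluene, −78 °C) to reach 16; it makes no new compound.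

Further compounds
F1 | step 8 | ent-14 (mirror image of the Michael adduct) | CC(C)(C)[Si](c1ccccc1)(c1ccccc1)OC/C(=C/C(=O)OC(C)(C)C)CC[C@H]([C@@]1(C)CCCC(C)(C)C1=O)C(C(=O)OC(C)(C)C)C(=O)CP(=O)(OCC)OCC
F2 | step 8 | ent-15 | CC(C)(C)[Si](c1ccccc1)(c1ccccc1)OC/C(=C/C(=O)OC(C)(C)C)CC[C@H]1[C@H](C(=O)OC(C)(C)C)C(=O)C=C2C(C)(C)CCC[C@]12C
F3 | step 8 | ent-16 | CC(C)(C)[Si](c1ccccc1)(c1ccccc1)OC/C(=C/C(=O)OC(C)(C)C)CC[C@H]1[C@H](C(=O)OC(C)(C)C)[C@@H](O)C=C2C(C)(C)CCC[C@]12C
F4 | step 8 | O-methylmandelate ester of 16, (S)-methoxy(phenyl)acetate at O7 | CC(C)(C)[Si](c1ccccc1)(c1ccccc1)OC/C(=C/C(=O)OC(C)(C)C)CC[C@@H]1[C@@H](C(=O)OC(C)(C)C)[C@H](OC(=O)[C@@H](OC)c3ccccc3)C=C2C(C)(C)CCC[C@@]12C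
F5 | step 8 | O-methylmandelate ester of ent-16, (S)-methoxy(phenyl)acetate at O7 | CC(C)(C)[Si](c1ccccc1)(c1ccccc1)OC/C(=C/C(=O)OC(C)(C)C)CC[C@H]1[C@H](C(=O)OC(C)(C)C)[C@@H](OC(=O)[C@@H](OC)c3ccccc3)C=C2C(C)(C)CCC[C@]12C
F6 | step 10 | allylic formate of 16 | CC(C)(C)[Si](c1ccccc1)(c1ccccc1)OC/C(=C/C(=O)OC(C)(C)C)CC[C@@H]1[C@@H](C(=O)OC(C)(C)C)[C@H](OC=O)C=C2C(C)(C)CCC[C@@]12C
F0 | step 9 | none | none
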